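**Plan**

Terpenoid numbering is used for the decalin: ring A is C1–C5 and C10, ring B is C5–C10, C11 is the benzylic CH2, and C4 carries the methyl and the 4-methylpent-3-enyl groups.
Retrosynthesis: the aryl–C11 bond is cut first (B-alkyl Suzuki–Miyaura), then C9=C11 and the C8 methyl/C7=C8 unit are traced back to a C9 ketone. Ring A is cut at C1–C10 and C2–C3 in one event, and the C4–C5 bond by a retro-Claisen step.
Forward: ring B comes first as a cyclohexenol made from 2-iodocyclohex-2-enone. The Claisen rearrangement attaches the quaternary C4 aldehyde to C5 and leaves a 2-methylidenecyclohexanol. Ring A is then closed onto ring B in one flask, the C9 ketone is turned into the 7,9(11)-diene, and the arene is joined last.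
Enabling feature: in aldehyde 12 the C9 carbinol next to the exocyclic C10 methylidene of ring B is a latent, regiodefined C9–C10 enolate that already holds the future C10 methyl. The non-enolisable C3 aldehyde on quaternary C4 lies where a two-carbon vinylphosphonium unit can bridge C10 and C3.
Stereochemistry: the C9 carbinol (CBS reduction) steers the Claisen rearrangement (C5 by face, C4 by the Z-enol ether in a chair transition state). C5 then steers C10 in the annulation, and the C10 methyl steers the hydroboration at C9. The auxiliary C9 carbinol is erased as a ketone on the way.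

Key step: step 7

Remark: compounds 1, 2, 6, 13 and 23 and all reagents named below are taken to be commercial.

Step 1
Reactants: 1 5-bromo-2-methylpent-2-ene; 2 propyne
Product: 5 (1Z)-1-iodo-2,6-dimethylhepta-1,5-diene, via Grignard reagent 3 (not isolated), via alkenylcopper 4 (not isolated)
Conditions: Mg, Et2O; CuBr·SMe2, Et2O–Me2S, −45 °C; 2, −25 °C; I2, THF, −50 → 0 °C
Reagents that add atoms: iodine, II
Why: Syn-carbocupration of propyne places copper on the terminal carbon cis to the new 4-methylpent-3-enyl group and iodinolysis goes with retention, so the Z-trisubstituted vinyl iodide should result (carbometalation–iodination).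

Step 2
Reactants: 6 2-iodocyclohex-2-en-1-one
Product: 7 (1R)-2-iodocyclohex-2-en-1-ol
Conditions: (S)-2-methyl-CBS-oxazaborolidine (10 mol %), BH3·SMe2, THF, −20 °C; MeOH quench
Reagents that add atoms: none
Why: CBS reduction with the iodoalkene arm as the large group should deliver hydride to one carbonyl face and set the carbinol centre as R, the only stereocentre of the route that is set by a reagent.

Step 3
Reactants: 7 (1R)-2-iodocyclohex-2-en-1-ol
Product: 8 tert-butyl{[(1R)-2-iodocyclohex-2-en-1-yl]oxy}dimethylsilane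
Conditions: TBSCl, imidazole, DMF, rt
Reagents that add atoms: tert-butyldimethylsilyl chloride, CC(C)(C)[Si](C)(C)Cl
Why: Silylation gives a bulky silyl ether that leaves only the later primary hydroxyl free for O-vinylation and that should sit pseudoaxial to shield one ring face in step 5.

Step 4
Reactants: 8 tert-butyl{[(1R)-2-iodocyclohex-2-en-1-yl]oxy}dimethylsilane
Product: 9 [(6R)-6-{[tert-butyl(dimethyl)silyl]oxy}cyclohex-1-en-1-yl]methanol
Conditions: Bu3SnCH2OH, Pd(PPh3)4 (5 mol %), 1,4-dioxane, 90 °C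
Reagents that add atoms: (tributylstannyl)methanol, CCCC[Sn](CCCC)(CCCC)CO
Why: Stille coupling transfers the hydroxymethyl group to the ring sp2 carbon and does not touch the carbinol centre.

Step 5
Reactants: 9 [(6R)-6-{[tert-butyl(dimethyl)silyl]oxy}cyclohex-1-en-1-yl]methanol; 5 (1Z)-1-iodo-2,6-dimethylhepta-1,5-diene
Product: 11 (2R)-2-[(1R,3R)-3-{[tert-butyl(dimethyl)silyl]oxy}-2-methylidenecyclohexyl]-2,6-dimethylhept-5-enal, via allyl vinyl ether 10 (not isolated)
Conditions: CuI (10 mol %), 3,4,7,8-tetramethyl-1,10-phenanthroline (20 mol %), Cs2CO3, toluene, 80 °C; then o-xylene, 130 °C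
Reagents that add atoms: none
Why: Ullmann-type C–O coupling keeps the Z geometry of 5, and Claisen rearrangement of 10 through a chair transition state on the face anti to the pseudoaxial silyloxy group forms C4–C5, so the Z-enol ether should fix quaternary C4 relative to C5 and the carbinol should fix C5; the minor facial isomer is a diastereomer and can be removed.

Step 6
Reactants: 11 (2R)-2-[(1R,3R)-3-{[tert-butyl(dimethyl)silyl]oxy}-2-methylidenecyclohexyl]-2,6-dimethylhept-5-enal
Product: 12 (2R)-2-[(1R,3R)-3-hydroxy-2-methylidenecyclohexyl]-2,6-dimethylhept-5-enal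
Conditions: Bu4NF, AcOH, THF, 0 °C → rt
Reagents that add atoms: none
Why: Fluoride desilylation frees the allylic hydroxyl that the key step needs, and the non-enolisable aldehyde and the trans-placed hydroxyl cannot form a lactol.

Step 7
Reactants: 12 (2R)-2-[(1R,3R)-3-hydroxy-2-methylidenecyclohexyl]-2,6-dimethylhept-5-enal; 13 vinyltriphenylphosphonium bromide
Product: 17 (4aS,5S,8aS)-5,8a-dimethyl-5-(4-methylpent-3-en-1-yl)-3,4,4a,5,8,8a-hexahydronaphthalen-1(2H)-one, via lithium alkoxide 14 (not isolated), via lithium enolate 15 (not isolated), via phosphonium ylide 16 (not isolated)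
Conditions: LiN(SiMe3)2 (1.05 equiv), THF, −78 → 0 °C; [Rh(cod)(dppe)]BF4 (5 mol %, pre-activated with H2), 50 °C; then 13 (1.3 equiv) in DMSO, 0 → 50 °C
Reagents that add atoms: none
Why: Proposed new method: deprotonation of the C9 hydroxyl gives alkoxide 14, in which [Rh(cod)(dppe)]BF4 performs β-hydride elimination at C9 and returns the hydride to the terminal carbon of the bound exocyclic enone, so the C10 methyl and the tetrasubstituted C9–C10 lithium enolate 15 arise without external reductant and without any C8 enolate; 15 then adds to 13 (C10–C1) to give ylide 16, which closes ring A by intramolecular Wittig olefination of the C3 aldehyde (C2=C3). The closest known reaction types are the rhodium-catalysed isomerisation of allylic lithium alkoxides to regiodefined enolates trapped in situ by electrophiles, and the Michael–Wittig annulation of carbonyl-tethered enolates with vinylphosphonium salts; their union in one flask is new. Ring A closes as a six-membered ring by 6-exo-trig attack of the ylide carbon on the aldehyde carbon, followed by collapse of the oxaphosphetane to the cis ring alkene. The only new stereocentre, C10, is set in the Michael step: the C5 side chain, pushed pseudoaxial by allylic strain against the enolate methyl, blocks one face, so C1 should enter anti to it and the ring fusion should become trans. The step needs chemoselectivity toward the aldehyde: the hydride is passed on within the rhodium-bound enone, the aldehyde is non-enolisable and out of reach of the enolate carbon (a four-membered ring), and 13 is added only after the alkoxide is consumed so that O-addition to the phosphonium salt cannot compete.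

Step 8
Reactants: 17 (4aS,5S,8aS)-5,8a-dimethyl-5-(4-methylpent-3-en-1-yl)-3,4,4a,5,8,8a-hexahydronaphthalen-1(2H)-one
Product: 18 (4aS,5R,8aS)-5,8a-dimethyl-5-(4-methylpent-3-en-1-yl)octahydronaphthalen-1(2H)-one
Conditions: H2 (1 atm), RhCl(PPh3)3 (5 mol %), benzene–EtOH, rt
Reagents that add atoms: none
Why: Homogeneous hydrogenation with RhCl(PPh3)3 reduces the cis-disubstituted ring alkene much faster than the trisubstituted side-chain alkene and leaves the ketone alone.

Step 9
Reactants: 18 (4aS,5R,8aS)-5,8a-dimethyl-5-(4-methylpent-3-en-1-yl)octahydronaphthalen-1(2H)-one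
Product: 20 (4aS,5R,8aS)-2,5,8a-trimethyl-5-(4-methylpent-3-en-1-yl)octahydronaphthalen-1(2H)-one (both C2 epimers), via lithium enolate 19 (not isolated)
Conditions: LiN(i-Pr)2, THF, −78 °C; MeI, −78 → 0 °C
Reagents that add atoms: iodomethane, CI
Why: The ketone can enolise only toward C8 because C10 is quaternary, so enolate alkylation puts the methyl on C8, whose configuration does not matter because it becomes sp2 in step 10.

Step 10
Reactants: 20 (4aS,5R,8aS)-2,5,8a-trimethyl-5-(4-methylpent-3-en-1-yl)octahydronaphthalen-1(2H)-one (both C2 epimers)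
Product: 21 (4aS,5R,8aS)-2,5,8a-trimethyl-5-(4-methylpent-3-en-1-yl)-4a,5,6,7,8,8a-hexahydronaphthalen-1(4H)-one
Conditions: IBX (2.5 equiv), DMSO–toluene, 75 °C
Reagents that add atoms: none
Why: IBX dehydrogenation of the α-methyl ketone should give the endocyclic C7=C8 enone and funnel both C8 epimers into one compound.

Step 11
Reactants: 21 (4aS,5R,8aS)-2,5,8a-trimethyl-5-(4-methylpent-3-en-1-yl)-4a,5,6,7,8,8a-hexahydronaphthalen-1(4H)-one
Product: 22 (4aS,5R,8aS)-2,5,8a-trimethyl-1-methylidene-5-(4-methylpent-3-en-1-yl)-1,4,4a,5,6,7,8,8a-octahydronaphthalene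
Conditions: Ph3PCH3Br, KOt-Bu, toluene, 90 °C
Reagents that add atoms: methyltriphenylphosphonium bromide, C[P+](c1ccccc1)(c1ccccc1)c1ccccc1.[Br-]
Why: Wittig methylenation under forcing conditions converts the hindered C9 ketone, which has no α-hydrogen at C10, into the 1,3-diene with the exocyclic C9=C11 bond.

Step 12
Reactants: 23 methyl 4-hydroxy-3-iodobenzoate
Product: 24 methyl 4-[(2,2-dimethylpropanoyl)oxy]-3-iodobenzoate
Conditions: t-BuCOCl, Et3N, DMAP (cat.), CH2Cl2, 0 °C → rt
Reagents that add atoms: pivaloyl chloride, CC(C)(C)C(=O)Cl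
Why: Esterification masks the phenol as a pivalate that should survive the cross-coupling and falls off together with the methyl ester in step 14.

Step 13
Reactants: 22 (4aS,5R,8aS)-2,5,8a-trimethyl-1-methylidene-5-(4-methylpent-3-en-1-yl)-1,4,4a,5,6,7,8,8a-octahydronaphthalene; 24 methyl 4-[(2,2-dimethylpropanoyl)oxy]-3-iodobenzoate
Product: 26 methyl 4-[(2,2-dimethylpropanoyl)oxy]-3-{[(1S,4aS,5R,8aS)-2,5,8a-trimethyl-5-(4-methylpent-3-en-1-yl)-1,4,4a,5,6,7,8,8a-octahydronaphthalen-1-yl]methyl}benzoate, via alkylborane 25 (not isolated)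
Conditions: 9-BBN, THF, rt; then 24, Pd(dppf)Cl2 (5 mol %), K3PO4 (3 M aq), DMF, 50 °C
Reagents that add atoms: none
Why: 9-BBN should add only to the 1,1-disubstituted exocyclic alkene and from the face opposite the axial C10 methyl, which puts hydrogen α and the boron-bearing CH2 β at C9, and B-alkyl Suzuki–Miyaura coupling then forms the C11–aryl bond.

Step 14
Reactants: 26 methyl 4-[(2,2-dimethylpropanoyl)oxy]-3-{[(1S,4aS,5R,8aS)-2,5,8a-trimethyl-5-(4-methylpent-3-en-1-yl)-1,4,4a,5,6,7,8,8a-octahydronaphthalen-1-yl]methyl}benzoate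
Product: 27 jaspic acid, 4-hydroxy-3-{[(1S,4aS,5R,8aS)-2,5,8a-trimethyl-5-(4-methylpent-3-en-1-yl)-1,4,4a,5,6,7,8,8a-octahydronaphthalen-1-yl]methyl}benzoic acid
Conditions: LiOH, THF–MeOH–H2O, 45 °C; then HCl (1 M) to pH 3, 0 °C
Reagents that add atoms: lithium hydroxide, [Li+].[OH-]
Why: Saponification cleaves the methyl ester and the aryl pivalate in one operation under conditions that should leave the alkenes and all four stereocentres untouched.

**Compound list**

1 | 5-bromo-2-methylpent-2-ene | CC(C)=CCCBr | starting material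
2 | propyne | CC#C | starting material
3 | (4-methylpent-3-en-1-yl)magnesium bromide | CC(C)=CCC[Mg]Br | intermediate
4 | [(1Z)-2,6-dimethylhepta-1,5-dien-1-yl]copper (MgBr2 complex) | [Cu]/C=C(/C)CCC=C(C)C | intermediate
5 | (1Z)-1-iodo-2,6-dimethylhepta-1,5-diene | I/C=C(/C)CCC=C(C)C | intermediate
6 | 2-iodocyclohex-2-en-1-one | O=C1CCCC=C1I | starting material
7 | (1R)-2-iodocyclohex-2-en-1-ol | O[C@@H]1CCCC=C1I | intermediate
8 | tert-butyl{[(1R)-2-iodocyclohex-2-en-1-yl]oxy}dimethylsilane | CC(C)(C)[Si](C)(C)O[C@@H]1CCCC=C1I | intermediate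
9 | [(6R)-6-{[tert-butyl(dimethyl)silyl]oxy}cyclohex-1-en-1-yl]methanol | OCC1=CCCC[C@H]1O[Si](C)(C)C(C)(C)C | intermediate
10 | tert-butyl{[(1R)-2-({[(1Z)-2,6-dimethylhepta-1,5-dien-1-yl]oxy}methyl)cyclohex-2-en-1-yl]oxy}dimethylsilane | CC(C)(C)[Si](C)(C)O[C@@H]1CCCC=C1CO/C=C(/C)CCC=C(C)C | intermediate
11 | (2R)-2-[(1R,3R)-3-{[tert-butyl(dimethyl)silyl]oxy}-2-methylidenecyclohexyl]-2,6-dimethylhept-5-enal | O=C[C@](C)(CCC=C(C)C)[C@@H]1CCC[C@@H](O[Si](C)(C)C(C)(C)C)C1=C | intermediate
12 | (2R)-2-[(1R,3R)-3-hydroxy-2-methylidenecyclohexyl]-2,6-dimethylhept-5-enal | O=C[C@](C)(CCC=C(C)C)[C@@H]1CCC[C@@H](O)C1=C | intermediate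
13 | vinyltriphenylphosphonium bromide | C=C[P+](c1ccccc1)(c1ccccc1)c1ccccc1.[Br-] | starting material
14 | lithium (1R,3R)-3-[(2R)-2,6-dimethyl-1-oxohept-5-en-2-yl]-2-methylidenecyclohexan-1-olate | O=C[C@](C)(CCC=C(C)C)[C@@H]1CCC[C@@H](O[Li])C1=C | intermediate
15 | lithium (6R)-6-[(2R)-2,6-dimethyl-1-oxohept-5-en-2-yl]-2-methylcyclohex-1-en-1-olate | O=C[C@](C)(CCC=C(C)C)[C@@H]1CCCC(O[Li])=C1C | intermediate
16 | (2R)-2,6-dimethyl-2-{(1S,2S)-2-methyl-3-oxo-2-[2-(triphenyl-λ5-phosphanylidene)ethyl]cyclohexyl}hept-5-enal | O=C[C@](C)(CCC=C(C)C)[C@@H]1CCCC(=O)[C@@]1(C)CC=P(c1ccccc1)(c1ccccc1)c1ccccc1 | intermediate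
17 | (4aS,5S,8aS)-5,8a-dimethyl-5-(4-methylpent-3-en-1-yl)-3,4,4a,5,8,8a-hexahydronaphthalen-1(2H)-one | CC(C)=CCC[C@@]1(C)C=CC[C@]2(C)C(=O)CCC[C@@H]12 | intermediate
18 | (4aS,5R,8aS)-5,8a-dimethyl-5-(4-methylpent-3-en-1-yl)octahydronaphthalen-1(2H)-one | CC(C)=CCC[C@@]1(C)CCC[C@]2(C)C(=O)CCC[C@@H]12 | intermediate
19 | lithium enolate of 18 (C9–OLi, C8=C9) | CC(C)=CCC[C@@]1(C)CCC[C@]2(C)C(O[Li])=CCC[C@@H]12 | intermediate
20 | (4aS,5R,8aS)-2,5,8a-trimethyl-5-(4-methylpent-3-en-1-yl)octahydronaphthalen-1(2H)-one (both C2 epimers) | CC(C)=CCC[C@@]1(C)CCC[C@]2(C)C(=O)C(C)CC[C@@H]12 | intermediate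
21 | (4aS,5R,8aS)-2,5,8a-trimethyl-5-(4-methylpent-3-en-1-yl)-4a,5,6,7,8,8a-hexahydronaphthalen-1(4H)-one | CC(C)=CCC[C@@]1(C)CCC[C@]2(C)C(=O)C(C)=CC[C@@H]12 | intermediate
22 | (4aS,5R,8aS)-2,5,8a-trimethyl-1-methylidene-5-(4-methylpent-3-en-1-yl)-1,4,4a,5,6,7,8,8a-octahydronaphthalene | CC(C)=CCC[C@@]1(C)CCC[C@]2(C)C(=C)C(C)=CC[C@@H]12 | intermediate
23 | methyl 4-hydroxy-3-iodobenzoate | COC(=O)c1ccc(O)c(I)c1 | starting material
24 | methyl 4-[(2,2-dimethylpropanoyl)oxy]-3-iodobenzoate | COC(=O)c1ccc(OC(=O)C(C)(C)C)c(I)c1 | intermediate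
25 | 9-{[(1S,4aS,5R,8aR)-2,5,8a-trimethyl-5-(4-methylpent-3-en-1-yl)-1,4,4a,5,6,7,8,8a-octahydronaphthalen-1-yl]methyl}-9-borabicyclo[3.3.1]nonane | CC(C)=CCC[C@@]1(C)CCC[C@]2(C)[C@@H](CB3C4CCCC3CCC4)C(C)=CC[C@@H]12 | intermediate
26 | methyl 4-[(2,2-dimethylpropanoyl)oxy]-3-{[(1S,4aS,5R,8aS)-2,5,8a-trimethyl-5-(4-methylpent-3-en-1-yl)-1,4,4a,5,6,7,8,8a-octahydronaphthalen-1-yl]methyl}benzoate | CC(C)=CCC[C@@]1(C)CCC[C@]2(C)[C@@H](Cc3cc(C(=O)OC)ccc3OC(=O)C(C)(C)C)C(C)=CC[C@@H]12 | intermediate
27 | jaspic acid, 4-hydroxy-3-{[(1S,4aS,5R,8aS)-2,5,8a-trimethyl-5-(4-methylpent-3-en-1-yl)-1,4,4a,5,6,7,8,8a-octahydronaphthalen-1-yl]methyl}benzoic acid | CC(C)=CCC[C@@]1(C)CCC[C@]2(C)[C@@H](Cc3cc(C(=O)O)ccc3O)C(C)=CC[C@@H]12 | target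

Total step count: 14. Longest linear sequence: 12 steps (steps 2 to 11, then 13 and 14).

**Steps most likely to fail**

Step 7. The rhodium hydride formed from alkoxide 14 may be diverted before the phosphonium salt is engaged, by decarbonylation of the aldehyde, by hydride transfer to the aldehyde, or by aldol capture of enolate 15; ring A would then not close. The fallback uses known chemistry only, sets out from 11 and comes back at 17, with the two ring A bonds made in separate operations. Wittig methylenation of the aldehyde of 11 (Ph3PCH3Br, KOt-Bu) gives the vinyl compound F1. Bu4NF frees the allylic alcohol F2, and MnO2 oxidises it to the exocyclic enone F3. Conjugate reduction with K[(s-Bu)3BH] at −78 °C, followed in the same flask by allyl bromide, should alkylate C10 anti to the C5 side chain and give the allyl ketone F4. Ring-closing metathesis between the C4 vinyl and the C10 allyl groups with the second-generation Grubbs catalyst RuCl2(=CHPh)(PCy3)(H2IMes) then gives 17.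

Step 5. The C–O coupling of the hindered trisubstituted iodide may be slow, and Z/E scrambling of the copper-bound alkenyl unit at the rearrangement temperature would erode the configuration of quaternary C4. The fallback builds the enol ether on the alcohol by carbometalation instead of by cross-coupling; it sets out from 9 and comes back at 11. Alcohol 9 with KH and trichloroethylene gives the 1,2-dichlorovinyl ether F5. Treatment with n-BuLi (2 equiv) and then bromide 1 (NaI, DMPU) gives the alkynyl ether F6. Syn-addition of MeCu·MgBr2, which places copper on the oxygen-bearing carbon and methyl cis to it, followed by aqueous NH4Cl, should give vinyl ether 10 as the Z isomer only, and heating in o-xylene then gives 11.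

Step 13. Transmetalation of the β-branched primary alkylborane 25 may be slow, so that protodeboronation and ester hydrolysis overtake the cross-coupling. The fallback reverses the polarity of the coupling partners; it sets out from 22 and comes back at 26. Hydroboration of 22 with 9-BBN and oxidation with NaBO3 gives the primary alcohol F7, and PPh3, I2 and imidazole turn it into the iodide F8. Iodide 24 is converted with i-PrMgCl·LiCl (−40 °C) and ZnCl2 into the arylzinc chloride F9. Negishi coupling of F8 with F9 under PdCl2(IPr)(3-chloropyridine), where IPr is 1,3-bis(2,6-diisopropylphenyl)imidazol-2-ylidene, gives 26.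

Further compounds
F1 | step 7 | methylenation product of 11: tert-butyl{[3-(3,7-dimethylocta-1,6-dien-3-yl)-2-methylidenecyclohexyl]oxy}dimethylsilane, all stereocentres as in 11 | C=C[C@](C)(CCC=C(C)C)[C@@H]1CCC[C@@H](O[Si](C)(C)C(C)(C)C)C1=C
F2 | step 7 | 3-(3,7-dimethylocta-1,6-dien-3-yl)-2-methylidenecyclohexan-1-ol, all stereocentres as in 12 | C=C[C@](C)(CCC=C(C)C)[C@@H]1CCC[C@@H](O)C1=C
F3 | step 7 | 3-(3,7-dimethylocta-1,6-dien-3-yl)-2-methylidenecyclohexan-1-one, both stereocentres as in 12 | C=C[C@](C)(CCC=C(C)C)[C@@H]1CCCC(=O)C1=C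
F4 | step 7 | 3-(3,7-dimethylocta-1,6-dien-3-yl)-2-methyl-2-(prop-2-en-1-yl)cyclohexan-1-one, allyl group trans to the side chain | C=C[C@](C)(CCC=C(C)C)[C@@H]1CCCC(=O)[C@@]1(C)CC=C
F5 | step 5 | tert-butyl{[(1R)-2-({[(E)-1,2-dichloroethenyl]oxy}methyl)cyclohex-2-en-1-yl]oxy}dimethylsilane | Cl/C=C(/Cl)OCC1=CCCC[C@H]1O[Si](C)(C)C(C)(C)C
F6 | step 5 | tert-butyldimethyl{[(1R)-2-{[(6-methylhept-5-en-1-yn-1-yl)oxy]methyl}cyclohex-2-en-1-yl]oxy}silane | CC(C)=CCCC#COCC1=CCCC[C@H]1O[Si](C)(C)C(C)(C)C
F7 | step 13 | [(1S,4aS,5R,8aS)-2,5,8a-trimethyl-5-(4-methylpent-3-en-1-yl)-1,4,4a,5,6,7,8,8a-octahydronaphthalen-1-yl]methanol | CC(C)=CCC[C@@]1(C)CCC[C@]2(C)[C@@H](CO)C(C)=CC[C@@H]12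
F8 | step 13 | the corresponding primary iodide, 1-(iodomethyl) analogue of F7 with the same configuration | CC(C)=CCC[C@@]1(C)CCC[C@]2(C)[C@@H](CI)C(C)=CC[C@@H]12
F9 | step 13 | chloro{2-[(2,2-dimethylpropanoyl)oxy]-5-(methoxycarbonyl)phenyl}zinc | COC(=O)c1ccc(OC(=O)C(C)(C)C)c([Zn]Cl)c1
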